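**Retrosynthetic overview** (target numbering: C1 = quaternary carbinol, C3 = CHOH, C4=C5 = ring alkene)
1. 17 ⇒ 16: the only ring built, the cyclohexene, is closed last by ring-closing metathesis (C4=C5) of an acyclic (3S,5S)-1,7-diene diol.
2. 16 ⇒ 13 + 14: the C1–chain bond comes from chelate-controlled addition of the chain Grignard reagent to a β-hydroxy allyl ketone; the C3 hydroxyl steers the quaternary carbinol.
3. 13 ⇒ 12 ⇒ 6 + 7 + 8 (key step): C2 of 1,3-dithiane, a masked carbonyl dianion, is joined in one flask to the CH2 of (R)-2-vinyloxirane (C1–C2) and to allyl bromide (C1–C6), both electrophilic carbons; the epoxide supplies the C3 stereocentre.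
4. 14 ⇐ 5 ⇐ 4 ⇐ 1 + 2: acetylide alkylation, then Lindlar semi-hydrogenation for the Z alkene.

Assumption: (R)-2-vinyloxirane (7) is bought as the single enantiomer (it is sold as such, made from the cheap racemate by hydrolytic kinetic resolution).

**Step 1**
Reactants: 1 5-phenylpent-1-yne; 2 1,11-dibromoundecane
Product: 4 (16-bromohexadec-4-yn-1-yl)benzene, via lithium acetylide 3 (not isolated)
Conditions: n-BuLi (1.0 equiv), THF, −78 °C; then 2 (3 equiv), DMPU, −78 °C → rt, 12 h
Reagents that add atoms: none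
Why: SN2 alkylation of a lithium acetylide by a primary alkyl bromide, the threefold excess of the symmetrical dibromide (recovered) keeping double alkylation low; no stereocentre is involved.

**Step 2**
Reactants: 4 (16-bromohexadec-4-yn-1-yl)benzene
Product: 5 [(4Z)-16-bromohexadec-4-en-1-yl]benzene
Conditions: H2 (1 atm), Pd/CaCO3 poisoned with Pb(OAc)2 (Lindlar catalyst), quinoline, hexane, rt
Reagents that add atoms: none
Why: Lindlar semi-hydrogenation delivers both hydrogens to one face of the alkyne on the poisoned Pd surface, giving the Z alkene and leaving the primary C–Br bond alone.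

**Step 3 (key step)**
Reactants: 6 1,3-dithiane; 7 (2R)-2-ethenyloxirane; 8 3-bromoprop-1-ene (allyl bromide)
Product: 12 (2S)-1-[2-(prop-2-en-1-yl)-1,3-dithian-2-yl]but-3-en-2-ol, via 2-lithio-1,3-dithiane 9 (not isolated), via lithium alkoxide 10 (not isolated), via C,O-dilithio species 11 (not isolated)
Conditions: n-BuLi (1.05 equiv), THF, −30 °C; 7 (1.0 equiv), −78 → 0 °C; n-BuLi (1.1 equiv), −30 °C, 3 h; 8 (1.0 equiv), −78 → 0 °C; H2O
Reagents that add atoms: none
Why: Corey–Seebach dithiane umpolung used twice on one carbon in one flask: lithiated C2 (a masked acyl anion) opens the vinyl epoxide by SN2 at its unhindered CH2, so the C–O bond of the stereocentre is never broken and (R)-7 gives the (S)-alkoxide, and the C,O-dianion formed by the second lithiation is allylated on carbon because the dithiane carbanion is far more nucleophilic than the lithium alkoxide.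

**Step 4**
Reactants: 12 (2S)-1-[2-(prop-2-en-1-yl)-1,3-dithian-2-yl]but-3-en-2-ol
Product: 13 (6S)-6-hydroxyocta-1,7-dien-4-one
Conditions: MeI (10 equiv), CaCO3, MeCN/H2O (9:1), 40 °C; filtered, concentrated cold, used crude at once (no silica)
Reagents that add atoms: water, O
Why: Alkylative dithiane hydrolysis (dethioacetalisation) runs at neutral pH under CaCO3 buffering and ignores alkenes, so the β-hydroxy β′,γ′-unsaturated ketone is released without alkene migration or dehydration and the carbinol stereocentre is untouched.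

**Step 5**
Reactants: 13 (6S)-6-hydroxyocta-1,7-dien-4-one; 5 [(4Z)-16-bromohexadec-4-en-1-yl]benzene
Product: 16 (3S,5S)-5-[(12Z)-16-phenylhexadec-12-en-1-yl]octa-1,7-diene-3,5-diol, via Grignard reagent 14 (not isolated), via bromomagnesium alkoxide 15 (not isolated)
Conditions: 5 (2.6 equiv), Mg, I2 (cat.), Et2O, 35 °C; then 13 (1 equiv) in CH2Cl2, −78 → −40 °C; H2O
Reagents that add atoms: none
Why: Chelation-controlled (Cram-chelate, 1,3-induction) Grignard addition: the first equivalent of 14 makes magnesium alkoxide 15, whose six-membered chelate to the ketone is a half-chair with the vinyl group pseudo-equatorial, and the next equivalent attacks axially on the face that leads to a chair (the trajectory that gives syn diols in chelate-controlled reductions), so the chain enters trans to the vinyl group and the new tertiary hydroxyl is syn to the C3 hydroxyl along the carbon backbone that becomes the ring, i.e. (3S,5S).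

**Step 6**
Reactants: 16 (3S,5S)-5-[(12Z)-16-phenylhexadec-12-en-1-yl]octa-1,7-diene-3,5-diol
Product: 17 (1S,3S)-1-[(12Z)-16-phenylhexadec-12-en-1-yl]cyclohex-4-ene-1,3-diol
Conditions: second-generation Grubbs catalyst RuCl2(=CHPh)(PCy3)(H2IMes) (2 mol %), CH2Cl2 (5 mM), 25 °C, 30 min, Ar sparge; ethyl vinyl ether quench
Reagents that add atoms: none
Why: Ring-closing metathesis of the two terminal alkenes releases ethene and closes the six-membered ring much faster than the carbene touches the internal Z alkene, and since neither stereocentre is involved the syn (3S,5S) diol becomes the cis (1S,3S) ring diol.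

**Compound list**
1 | 5-phenylpent-1-yne | C#CCCCc1ccccc1 | starting material
2 | 1,11-dibromoundecane | BrCCCCCCCCCCCBr | starting material
3 | lithium 5-phenylpent-1-yn-1-ide | [Li]C#CCCCc1ccccc1 | intermediate
4 | (16-bromohexadec-4-yn-1-yl)benzene | BrCCCCCCCCCCCC#CCCCc1ccccc1 | intermediate
5 | [(4Z)-16-bromohexadec-4-en-1-yl]benzene | BrCCCCCCCCCCC/C=C\CCCc1ccccc1 | intermediate
6 | 1,3-dithiane | C1CSCSC1 | starting material
7 | (2R)-2-ethenyloxirane ((R)-2-vinyloxirane) | C=C[C@@H]1CO1 | starting material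
8 | 3-bromoprop-1-ene (allyl bromide) | C=CCBr | starting material
9 | 2-lithio-1,3-dithiane | [Li]C1SCCCS1 | intermediate
10 | lithium (2S)-1-(1,3-dithian-2-yl)but-3-en-2-olate | C=C[C@@H](O[Li])CC1SCCCS1 | intermediate
11 | lithium (2S)-1-(2-lithio-1,3-dithian-2-yl)but-3-en-2-olate | C=C[C@@H](O[Li])CC1([Li])SCCCS1 | intermediate
12 | (2S)-1-[2-(prop-2-en-1-yl)-1,3-dithian-2-yl]but-3-en-2-ol | C=C[C@@H](O)CC1(CC=C)SCCCS1 | intermediate
13 | (6S)-6-hydroxyocta-1,7-dien-4-one | C=C[C@@H](O)CC(=O)CC=C | intermediate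
14 | bromo[(12Z)-16-phenylhexadec-12-en-1-yl]magnesium | Br[Mg]CCCCCCCCCCC/C=C\CCCc1ccccc1 | intermediate
15 | bromomagnesium (3S)-5-oxoocta-1,7-dien-3-olate | C=C[C@@H](O[Mg]Br)CC(=O)CC=C | intermediate
16 | (3S,5S)-5-[(12Z)-16-phenylhexadec-12-en-1-yl]octa-1,7-diene-3,5-diol | C=C[C@@H](O)C[C@](O)(CCCCCCCCCCC/C=C\CCCc1ccccc1)CC=C | intermediate
17 | (1S,3S)-1-[(12Z)-16-phenylhexadec-12-en-1-yl]cyclohex-4-ene-1,3-diol | O[C@@H]1C=CC[C@@](O)(CCCCCCCCCCC/C=C\CCCc2ccccc2)C1 | target

**Step count and risks**
Total steps: 6 (isolated products 4, 5, 12, 13, 16, 17). Longest linear sequence: 4 steps (steps 3, 4, 5, 6; the chain branch, steps 1, 2, 5, 6, is equally long).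

Step 3 is at risk because the second lithiation has to take place beside a lithium alkoxide; slow metalation or O-allylation would cost yield. The fallback sets out from 6 and comes back at 12. Dithiane 6 is lithiated (n-BuLi, THF, −30 °C) and allylated with 8 to give 2-(prop-2-en-1-yl)-1,3-dithiane F1. Lithiated F1 opens (S)-epichlorohydrin (ClC[C@@H]1CO1) at the oxirane CH2, and the alkoxide then closes onto CH2Cl to give (2S)-2-{[2-(prop-2-en-1-yl)-1,3-dithian-2-yl]methyl}oxirane F2 with the carbinol configuration retained. Excess dimethylsulfonium methylide (Me3SI, n-BuLi, THF, −10 °C → rt) opens the terminal epoxide and loses dimethyl sulfide to give the one-carbon-longer allylic alcohol, which is 12. This needs neither a vinyl epoxide nor a dianion.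

Step 5 is at risk because the CH2 between carbonyl and vinyl in 13 is acidic, so 14 may enolise it, and 1,3-chelate control with Grignard reagents is often only about 4–8:1 (the minor diastereomer would be removed after step 6). The fallback sets out from 5 and 6 and comes back at 17; it exchanges the roles of the two carbon nucleophiles and corrects C3 afterwards, and it also avoids ketone 13 altogether.
- Dithiane 6 is lithiated, opened with (S)-2-vinyloxirane (C=C[C@H]1CO1), lithiated again and alkylated with 5 (DMPU) to give (2R)-1-{2-[(12Z)-16-phenylhexadec-12-en-1-yl]-1,3-dithian-2-yl}but-3-en-2-ol F3.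
- MeI/CaCO3 frees (3R,17Z)-3-hydroxy-21-phenylhenicosa-1,17-dien-5-one F4, a ketone without β,γ-unsaturation.
- TiCl4 then allyltrimethylsilane (C=CC[Si](C)(C)C) in CH2Cl2 at −78 °C adds allyl to the titanium chelate by the same facial rule. This now gives (3R,5S)-5-[(12Z)-16-phenylhexadec-12-en-1-yl]octa-1,7-diene-3,5-diol F5, with the quaternary centre already correct and C3 wrong.
- Ring-closing metathesis as in step 6 gives the trans ring diol (1S,3R)-1-[(12Z)-16-phenylhexadec-12-en-1-yl]cyclohex-4-ene-1,3-diol F6.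
- Mitsunobu esterification (4-nitrobenzoic acid, PPh3, DIAD, THF, 0 °C) inverts only the secondary allylic carbinol to give (1S,5S)-5-hydroxy-5-[(12Z)-16-phenylhexadec-12-en-1-yl]cyclohex-2-en-1-yl 4-nitrobenzoate F7, and K2CO3/MeOH releases 17.

Step 6 is at risk because the ruthenium carbene may isomerise or ethenolyse the chain Z alkene. The fallback sets out from 4 and 13 and comes back at 17; it makes the Z alkene after the metathesis. Bromoalkyne 4 is turned (Mg, Et2O) into bromo(16-phenylhexadec-12-yn-1-yl)magnesium F8 and added to 13 as in step 5 to give (3S,5S)-5-(16-phenylhexadec-12-yn-1-yl)octa-1,7-diene-3,5-diol F9. Ring-closing metathesis gives (1S,3S)-1-(16-phenylhexadec-12-yn-1-yl)cyclohex-4-ene-1,3-diol F10; a remote internal alkyne is a poor partner for the carbene at 25 °C and high dilution. Lindlar semi-hydrogenation as in step 2, which does not reduce the ring alkene, then gives 17.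

**Further compounds**
F1 | step 3 | 2-(prop-2-en-1-yl)-1,3-dithiane | C=CCC1SCCCS1
F2 | step 3 | (2S)-2-{[2-(prop-2-en-1-yl)-1,3-dithian-2-yl]methyl}oxirane | C=CCC1(C[C@H]2CO2)SCCCS1
F3 | step 5 | (2R)-1-{2-[(12Z)-16-phenylhexadec-12-en-1-yl]-1,3-dithian-2-yl}but-3-en-2-ol | C=C[C@H](O)CC1(CCCCCCCCCCC/C=C\CCCc2ccccc2)SCCCS1
F4 | step 5 | (3R,17Z)-3-hydroxy-21-phenylhenicosa-1,17-dien-5-one | C=C[C@H](O)CC(=O)CCCCCCCCCCC/C=C\CCCc1ccccc1
F5 | step 5 | (3R,5S)-5-[(12Z)-16-phenylhexadec-12-en-1-yl]octa-1,7-diene-3,5-diol | C=C[C@H](O)C[C@](O)(CCCCCCCCCCC/C=C\CCCc1ccccc1)CC=C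
F6 | step 5 | (1S,3R)-1-[(12Z)-16-phenylhexadec-12-en-1-yl]cyclohex-4-ene-1,3-diol | O[C@H]1C=CC[C@@](O)(CCCCCCCCCCC/C=C\CCCc2ccccc2)C1
F7 | step 5 | (1S,5S)-5-hydroxy-5-[(12Z)-16-phenylhexadec-12-en-1-yl]cyclohex-2-en-1-yl 4-nitrobenzoate | O=C(O[C@@H]1C=CC[C@@](O)(CCCCCCCCCCC/C=C\CCCc2ccccc2)C1)c1ccc(cc1)[N+](=O)[O-]
F8 | step 6 | bromo(16-phenylhexadec-12-yn-1-yl)magnesium | Br[Mg]CCCCCCCCCCCC#CCCCc1ccccc1
F9 | step 6 | (3S,5S)-5-(16-phenylhexadec-12-yn-1-yl)octa-1,7-diene-3,5-diol | C=C[C@@H](O)C[C@](O)(CCCCCCCCCCCC#CCCCc1ccccc1)CC=C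
F10 | step 6 | (1S,3S)-1-(16-phenylhexadec-12-yn-1-yl)cyclohex-4-ene-1,3-diol | O[C@@H]1C=CC[C@@](O)(CCCCCCCCCCCC#CCCCc2ccccc2)C1
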